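**Retrosynthetic overview**
- The target is a (2S)-flavanone (naringenin core) with a 7-O-geranyl and an 8-C-geranyl group; the last step only removes a MOM group from O5.
- Key disconnection: the O1–C2 bond of ring C (retro-oxa-Michael) to a 2'-hydroxychalcone. Rings A and B are bought as aromatic building blocks; ring C is the only ring formed, and it closes in the key step by an enantioselective, enzymatic cyclisation (chalcone isomerase) that no small reagent matches on an unactivated chalcone.
- Enabling feature: C2 is the β-carbon of the aryl ketone C4, and O1 is a ring-A phenol oxygen ortho to that ketone. Ring C is therefore the conjugate-addition adduct of a 2'-hydroxychalcone, the substrate motif of chalcone isomerase; the second ortho oxygen (O5) is capped as MOM so that only the phenol flanked by the C8 geranyl group can close.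
- Chalcone: Claisen–Schmidt condensation of a ring-A acetophenone with 4-hydroxybenzaldehyde. Acetophenone: phloracetophenone, then C-geranylation, Mitsunobu 4-O-geranylation and site-selective MOM protection.

Key step: step 5

Assumption: the chalcone isomerase is a recombinant catalyst (expressed from a synthetic gene) and is not counted as a starting material; "geranyl" means (2E)-3,7-dimethylocta-2,6-dien-1-yl throughout.

**Route**

Step 1
Reactants: 1 2,4,6-trihydroxyacetophenone (phloracetophenone); 2 geranyl bromide
Product: 3 1-(3-geranyl-2,4,6-trihydroxyphenyl)ethanone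
Conditions: K2CO3 (anhydrous), acetone, reflux
Reagents that add atoms: none
Why: C-alkylation of the ambident phloracetophenone phenolate (SN2 at the primary allylic bromide) should place the geranyl group on one of the two equivalent free ring carbons and keep the E double bond, since no allyl cation is involved.

Step 2
Reactants: 3 1-(3-geranyl-2,4,6-trihydroxyphenyl)ethanone; 4 geraniol
Product: 5 1-[3-geranyl-4-(geranyloxy)-2,6-dihydroxyphenyl]ethanone
Conditions: PPh3, DIAD, THF, 0 °C to 23 °C
Reagents that add atoms: none
Why: Mitsunobu etherification, in which the 4-OH (para to the acetyl group, not hydrogen-bonded to it, and the most acidic phenol) should be alkylated on oxygen only, with SN2 displacement at C1 of geraniol keeping the E geometry.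

Step 3
Reactants: 5 1-[3-geranyl-4-(geranyloxy)-2,6-dihydroxyphenyl]ethanone
Product: 6 1-[3-geranyl-4-(geranyloxy)-2-hydroxy-6-(methoxymethoxy)phenyl]ethanone
Conditions: MOMCl (1.1 equiv), i-Pr2NEt, CH2Cl2, 0 °C to 23 °C
Reagents that add atoms: chloromethyl methyl ether (MOMCl), COCCl
Why: Site-selective MOM ether formation, in which the 6-OH with a free ortho position should react while the 2-OH, wedged between the acetyl and C-geranyl groups and then locked in a hydrogen bond to the carbonyl, stays free.

Step 4
Reactants: 6 1-[3-geranyl-4-(geranyloxy)-2-hydroxy-6-(methoxymethoxy)phenyl]ethanone; 7 4-hydroxybenzaldehyde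
Product: 8 (E)-1-[3-geranyl-4-(geranyloxy)-2-hydroxy-6-(methoxymethoxy)phenyl]-3-(4-hydroxyphenyl)prop-2-en-1-one
Conditions: KOH (50% aq.), EtOH, 23 °C; then AcOH to pH 6, 0 °C
Reagents that add atoms: none
Why: Claisen–Schmidt (crossed aldol) condensation, in which the methyl ketone enolate adds to the non-enolisable aldehyde and loss of water should give the (E)-enone, the MOM ether and both geranyl groups being inert to aqueous base.

Step 5
Reactants: 8 (E)-1-[3-geranyl-4-(geranyloxy)-2-hydroxy-6-(methoxymethoxy)phenyl]-3-(4-hydroxyphenyl)prop-2-en-1-one
Product: 9 (2S)-8-geranyl-7-(geranyloxy)-2-(4-hydroxyphenyl)-5-(methoxymethoxy)chroman-4-one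
Conditions: recombinant type 2 chalcone isomerase (Medicago sativa), potassium phosphate buffer pH 7.5, DMSO (10% v/v), hydroxypropyl-β-cyclodextrin, 30 °C
Reagents that add atoms: none
Why: Proposed new method: chalcone isomerase has not been shown to turn over a chalcone that carries C-geranyl, O-geranyl and 6'-O-MOM groups on ring A, so acceptance of 8 is the proposal, and the closest known reaction type is the chalcone isomerase-catalysed cyclisation of 2'-hydroxychalcones, 6'-deoxychalcones included, to (2S)-flavanones, by a protein fold that is also known to bind prenylated chalcones. The enzyme should bind 8 as its 2'-phenolate, polarise the enone carbonyl through its hydrogen-bond network and let the phenolate oxygen add to C-β of the enone, after which the enolate is protonated at C-α (intramolecular oxa-Michael addition). Ring C closes in the 6-endo-trig mode. The only new stereocentre, C2, is set by the enzyme cleft, which holds the B-ring arm so that the oxygen reaches the si face of C-β and should give the 2S configuration, as it does with its natural substrates. The step needs site selectivity between the two ortho oxygens of ring A and freedom from a racemic background reaction: the MOM group on O6' leaves the phenol next to the C-geranyl group as the only nucleophile, so only the 8-geranyl isomer can form, and a 6'-O-alkylated chalcone whose one phenol is chelated to the carbonyl should not close by itself at pH 7.5. No small-molecule catalyst is known to close an unactivated 2'-hydroxychalcone with comparable enantioselectivity, which is what the enzyme contributes here.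

Step 6
Reactants: 9 (2S)-8-geranyl-7-(geranyloxy)-2-(4-hydroxyphenyl)-5-(methoxymethoxy)chroman-4-one
Product: 10 (2S)-8-geranyl-7-(geranyloxy)-5-hydroxy-2-(4-hydroxyphenyl)chroman-4-one (CNP0103685.1)
Conditions: HCl (1 M in MeOH), THF, 0 °C to 23 °C
Reagents that add atoms: none
Why: Acid-catalysed acetal cleavage (MOM removal), in which the 5-O-MOM group peri to the C4 carbonyl should be lost under mild acid that leaves the allylic aryl ether, the trisubstituted alkenes and the C2 stereocentre (lost mainly through base-induced ring opening) untouched.

**Compound list**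
1 | 2,4,6-trihydroxyacetophenone (phloracetophenone) | CC(=O)c1c(O)cc(O)cc1O | starting material
2 | geranyl bromide, (2E)-1-bromo-3,7-dimethylocta-2,6-diene | CC(C)=CCC/C(C)=C/CBr | starting material
3 | 1-(3-geranyl-2,4,6-trihydroxyphenyl)ethanone | CC(=O)c1c(O)c(C/C=C(\C)CCC=C(C)C)c(O)cc1O | intermediate
4 | geraniol, (2E)-3,7-dimethylocta-2,6-dien-1-ol | CC(C)=CCC/C(C)=C/CO | starting material
5 | 1-[3-geranyl-4-(geranyloxy)-2,6-dihydroxyphenyl]ethanone | CC(=O)c1c(O)c(C/C=C(\C)CCC=C(C)C)c(OC/C=C(\C)CCC=C(C)C)cc1O | intermediate
6 | 1-[3-geranyl-4-(geranyloxy)-2-hydroxy-6-(methoxymethoxy)phenyl]ethanone | CC(=O)c1c(O)c(C/C=C(\C)CCC=C(C)C)c(OC/C=C(\C)CCC=C(C)C)cc1OCOC | intermediate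
7 | 4-hydroxybenzaldehyde | O=Cc1ccc(O)cc1 | starting material
8 | (E)-1-[3-geranyl-4-(geranyloxy)-2-hydroxy-6-(methoxymethoxy)phenyl]-3-(4-hydroxyphenyl)prop-2-en-1-one | O=C(/C=C/c1ccc(O)cc1)c1c(O)c(C/C=C(\C)CCC=C(C)C)c(OC/C=C(\C)CCC=C(C)C)cc1OCOC | intermediate
9 | (2S)-8-geranyl-7-(geranyloxy)-2-(4-hydroxyphenyl)-5-(methoxymethoxy)chroman-4-one | CC(C)=CCC/C(C)=C/COc1cc(OCOC)c2c(c1C/C=C(\C)CCC=C(C)C)O[C@H](c1ccc(O)cc1)CC2=O | intermediate
10 | (2S)-8-geranyl-7-(geranyloxy)-5-hydroxy-2-(4-hydroxyphenyl)chroman-4-one (CNP0103685.1) | CC(C)=CCC/C(C)=C/COc1cc(O)c2c(c1C/C=C(\C)CCC=C(C)C)O[C@H](c1ccc(O)cc1)CC2=O | target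

**Step count and risks**

Total step count: 6. Longest linear sequence: 6 steps (1 to 10).

Steps most likely to fail:

1. Step 5 (Proposed new method). The enzyme may not bind or turn over so bulky and lipophilic a substrate, the substrate may aggregate in buffer, or a slow uncatalysed closure may erode the enantiomeric purity. The fallback uses known chemistry, sets out from 8 and comes back at 9. Chalcone 8 would be closed without stereocontrol by NaOAc in refluxing EtOH (base-mediated oxa-Michael addition) to racemic 8-geranyl-7-(geranyloxy)-2-(4-hydroxyphenyl)-5-(methoxymethoxy)chroman-4-one F1. Kinetic resolution of F1 by asymmetric transfer hydrogenation with RuCl[(R,R)-TsDPEN](p-cymene) and HCO2H/Et3N (5:2), stopped near half conversion, should reduce the 2R enantiomer (hydride delivered anti to the 2-aryl group in the matched pair) to the cis alcohol (2R,4R)-8-geranyl-7-(geranyloxy)-2-(4-hydroxyphenyl)-5-(methoxymethoxy)chroman-4-ol F2. The unreduced 2S ketone is 9 and is separated by chromatography.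

2. Step 3. The MOM group may go on the wrong phenol (poor site selectivity) or on both. The fallback sets out from 5 and comes back at 6, replacing selective installation with selective removal. Both phenols would be capped (NaH, MOMCl, DMF) to give 1-[3-geranyl-4-(geranyloxy)-2,6-bis(methoxymethoxy)phenyl]ethanone F3, and one acetal would then be removed with catalytic HCl in MeOH at 0 °C. The MOM group wedged between the acetyl and geranyl groups is twisted out of conjugation and relieved of strain on cleavage, so it should leave first. The freed phenol then chelates the ketone and protects the remaining acetal, giving 6.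

3. Step 1. O-alkylation and double alkylation of the triphenol may compete with the wanted mono-C-alkylation (poor chemoselectivity). The fallback sets out from 1 and comes back at 5 by reversing the order of the two geranylations. Mitsunobu reaction of 1 with 4 (PPh3, DIAD, THF) should give the symmetric ether 1-[4-(geranyloxy)-2,6-dihydroxyphenyl]ethanone F4. C-geranylation of F4 with 2 (aqueous KOH, 0 °C) can then occur only at the one kind of free ring carbon, next to chelated and hindered phenols, and should give 5 directly, bypassing 3.

**Further compounds**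
F1 | step 5 | racemic 8-geranyl-7-(geranyloxy)-2-(4-hydroxyphenyl)-5-(methoxymethoxy)chroman-4-one | CC(C)=CCC/C(C)=C/COc1cc(OCOC)c2c(c1C/C=C(\C)CCC=C(C)C)OC(c1ccc(O)cc1)CC2=O
F2 | step 5 | (2R,4R)-8-geranyl-7-(geranyloxy)-2-(4-hydroxyphenyl)-5-(methoxymethoxy)chroman-4-ol | CC(C)=CCC/C(C)=C/COc1cc(OCOC)c2c(c1C/C=C(\C)CCC=C(C)C)O[C@@H](c1ccc(O)cc1)C[C@H]2O
F3 | step 3 | 1-[3-geranyl-4-(geranyloxy)-2,6-bis(methoxymethoxy)phenyl]ethanone | CC(=O)c1c(OCOC)c(C/C=C(\C)CCC=C(C)C)c(OC/C=C(\C)CCC=C(C)C)cc1OCOC
F4 | step 1 | 1-[4-(geranyloxy)-2,6-dihydroxyphenyl]ethanone | CC(=O)c1c(O)cc(OC/C=C(\C)CCC=C(C)C)cc1O
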